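## Analysis of the target

The target is a germacranolide: a ten-membered carbocycle (C1–C10) fused across C6–C7 to an α-methylene-γ-butyrolactone (O–C6, C7, C11, C12). It carries a C1 ketone, a C10 tertiary carbinol, a C8 isovalerate and a trisubstituted C4=C5 alkene that is Z (C3 and C6 cis). There are four stereocentres, all R. C6, C7 and C8 are contiguous: H6 and H7 are trans on the lactone, and the C8 oxygen is syn to C6 when C9–C8–C7–C11 is drawn as a zigzag. C10 is separated from them by the C9 methylene and stands 1,3-anti to the C8 oxygen. The sensitive groups are the exocyclic C11=C13 Michael acceptor, the allylic C6–O lactone bond, the C1/C10 α-ketol, the Z alkene and, whenever the C8 hydroxyl is free, the O6-to-O8 translactonisation path. The hard part is the medium ring: a ten-membered carbocycle with a cis trisubstituted alkene and six functionalised carbons must be closed against transannular strain without disturbing these groups. The strategy rests on one feature: the C1 carbonyl lies exactly two methylenes (C2, C3) from the sp2 carbon C4. C3 is therefore the β-carbon of a ketone homoenolate and C3–C4 is the retron of a homoenolate–alkenyl halide coupling, with the homoenolate stored as a cyclopropanol at C1.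

## Retrosynthetic reasoning

**28 back to 27 and 26 (no skeletal bond cut).** The C11=C13 bond is retired first: 28 is traced to the C13 trimethylammonium salt 27 and this to the tertiary amine 26. An α-methylene lactone would be attacked by the base of the ring closure and would insert an alkenylpalladium, whereas its amine adduct does neither. The forward steps must N-methylate the amine and expel it by β-elimination under conditions mild enough for the α-ketol and the allylic lactone.

**26 back to 25 (C3–C4).** The ring is opened at C3–C4: C4 becomes an alkenyl iodide of fixed Z geometry and C1–C3 a 1-substituted cyclopropanol. This bond is chosen over C5–C6, C7–C8 or C9–C10 because no stereocentre flanks it, so the ring closure cannot mis-set one. It also hides the C1 ketone in a group that survives acylation, amine addition and fluoride, and the homoenolate released is non-basic, which spares the esters. The gain is ring closure and ketone unveiling in one operation, with all four stereocentres already in place. The forward reaction must join C3 to C4 with retention of alkene geometry, faster than β-hydride elimination or oligomerisation.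

**25 back to 21 (functional group changes).** The free cyclopropanol and C10 hydroxyl of 25 go back to the bis-silyl ether 24, the amine to conjugate addition on the methylene lactone 23, and the C8 ester to alcohol 21 and acid chloride 22. The order (acylate, mask, desilylate) keeps the cyclopropanol protected until just before ring closure and caps the C8 hydroxyl before it can translactonise.

**21 back to 20 and 9 (C7–C8).** This cut divides the molecule into two fragments of similar size and removes two stereocentres at once. C8 becomes the carbonyl carbon of aldehyde 9 and C7 the γ-carbon of allylstannane 20, whose SE2' reaction also creates the exocyclic methylene. A C6–C7 cut would need an acyclic allyl metal carrying the C8 stereocentre, with less predictable facial control. The forward step must attack the butenolide face opposite the C6 substituent and give the 7,8-syn isomer. An open, Lewis-acid-promoted transition state is chosen because the ring locks C6 trans to the stannylmethyl group, a geometry from which a closed chair transition state would give the C8 epimer.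

**20 back to 16 and 17 (C7=C11 and the ester C–O).** The stannane goes back to allylic bromide 19. The butenolide of 19 is opened at C7=C11 (metathesis retron) to ester 18, that is, to secondary alcohol 16 and acid 17, which brings C11, C12 and C13 with the bromide in place. No palladium or strong base is needed, so the alkenyl iodide is safe, and C6 is the only stereocentre of this fragment.

**16 back to 10.** 16 is the slow-reacting enantiomer of racemic dienol 15, the adduct of Grignard reagent 14 and enal 13. The Z iodoalkene of 13 goes back through allylic alcohol 12 to alkynol 10, whose hydroxyl directs a trans-hydroalumination. A resolution is accepted because it is dependable at this early, inexpensive stage.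

**9 back to 1.** The aldehyde carbon of 9 (C8) goes back to a primary silyl ether in 8, and the silyloxycyclopropane to cyclopropanol 7. 7 arises by adding the two carbons of Grignard reagent 6 (C2 and C3) to the lactone carbonyl of 5. 5 comes from hydroxy lactone 4, and 4 from the chiral-pool diacid 1 through dioxolanone 2, which distinguishes the two carboxyl groups: the one on the carbinol carbon becomes C1, the other C8. C10 is therefore taken from the chiral pool.

## Alternatives that were turned down

**Alternative 1:** The ring is cut at C5–C6 and the lactone at its C12–O bond. In the forward step CrCl2 with catalytic NiCl2, the divalent chromium being regenerated at a cathode, turns a C5 alkenyl iodide into an alkenylchromium species that adds to a C6 aldehyde. The C6 alkoxide then closes the γ-lactone on a C12 ester, giving the 8-silyloxy germacranolide A1.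
- For it: chromium-mediated alkenyl–aldehyde addition is among the best-precedented medium-ring closures, it prefers aldehydes over the C1 ketone, and carbocycle and lactone form in one operation. On ring-closure precedent it is stronger than the chosen route.
- Against it: C6 would be created inside the macrocyclic transition state, with the 6,7-trans relation left to ring conformation. The aldehyde would carry at C7 a hydrogen that is α to the formyl group and γ to the acrylate, so epimerisation and alkene migration threaten before cyclisation. The acrylate and the α-ketol are exposed to low-valent chromium and nickel, and the electrochemical turnover is less proven on such substrates. A1 still needs desilylation and acylation at C8.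
- Comparison: the chosen route forms no stereocentre in the ring closure, unveils the ketone in the same step, and has the ester installed beforehand.

**Alternative 2:** A [3,3] disconnection traces C8–C9 of the cyclodecadienone A2 to a 1-alkenyl-6-isopropenylcyclohex-2-enol. In the forward step its potassium alkoxide (KH, crown ether) undergoes anionic oxy-Cope ring expansion: the cyclohexene C1–C6 bond breaks, C8–C9 forms, and A2 results with a 4Z enone and a 1(10)E alkene.
- For it: a ring expansion has no end-to-end cyclisation entropy and the pericyclic step is dependable, so on formation of the ten-membered ring it is stronger than the chosen route. The starting material is a cheap terpene.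
- Against it: A2 is far from the target. The ketone is at C6 and must be reduced with control. The 1(10) alkene must become the C1 ketone and C10 carbinol by regio- and face-selective oxidation on a flexible ring that also holds an enone. The lactone must be annulated at C7, and the C8 ether exchanged for the ester. Only C8 is preset, and C6, C7 and C10 would be set relative to it on a conformationally mobile ring, over ten or more further steps.
- Comparison: the chosen route sets the stereocentres on acyclic or five-membered-ring intermediates and needs two steps after ring closure.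

**Alternative 3:** The ring is cut at C9–C10. In the forward step SmI2 reduces a C9 bromide next to a C8 ketone to a samarium enolate that adds to the C10 methyl ketone, giving A3, the 8-oxo-10-hydroxy macrocycle with C1 held as a dithiane.
- For it: intramolecular samarium Reformatsky-type aldol reactions close medium rings well because the metal templates the two carbonyls, and the ring and the C10 carbinol arrive together. A hydroxyl-directed 1,3-anti reduction could then set C8. On templating it is stronger than the chosen route.
- Against it: C10, a quaternary centre, would be set in the macrocyclisation with only remote control. The electrophile is a ketone next to a fully substituted dithiane carbon. SmI2 reduces α-methylene lactones. With C8 as a ketone, H7 is α to it and the lactone oxygen at C6 is β, so β-elimination that opens the lactone, and epimerisation at C7, are built in. After A3 three steps remain (C8 reduction, acylation, dithiane removal in the presence of alkenes).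
- Comparison: the chosen route keeps C8 at the ester oxidation level throughout and creates no stereocentre in the ring closure.

Key step: step 18

Remark: atoms are numbered as in germacranolides (C14 and C15 are the methyls on C4 and C10). The C11 configuration drawn for 24–27 is the one expected under equilibrating protonation and is erased in step 20.

## Route

Step 1
Reactants: 1 (R)-citramalic acid [(2R)-2-hydroxy-2-methylbutanedioic acid]
Product: 2 2-[(4R)-2,2,4-trimethyl-5-oxo-1,3-dioxolan-4-yl]acetic acid
Conditions: 2,2-dimethoxypropane, TsOH·H2O (cat.), rt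
Reagents that add atoms: 2,2-dimethoxypropane, COC(C)(C)OC
Why: Acid-catalysed acetal exchange closes the five-membered dioxolanone on the α-hydroxy acid pair only, leaving the CH2CO2H arm (future C8) free and so differentiating the two carboxyl groups; the stereocentre (future C10) is not touched.

Step 2
Reactants: 2 2-[(4R)-2,2,4-trimethyl-5-oxo-1,3-dioxolan-4-yl]acetic acid
Product: 4 (3R)-3-hydroxy-3-methyloxolan-2-one, via hydroxyethyl dioxolanone 3 (not isolated)
Conditions: BH3·SMe2, THF, 0 °C to rt; MeOH; then TsOH·H2O (cat.), CH2Cl2, rt
Reagents that add atoms: none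
Why: Borane reduces the free carboxylic acid much faster than the dioxolanone carbonyl, and under acid the new primary alcohol transacylates onto the activated dioxolanone with loss of acetone (lactonisation), a sequence well established for the lower homologue malic acid.

Step 3
Reactants: 4 (3R)-3-hydroxy-3-methyloxolan-2-one
Product: 5 (3R)-3-methyl-3-[(triethylsilyl)oxy]oxolan-2-one
Conditions: Et3SiOTf, 2,6-lutidine, CH2Cl2, −78 to 0 °C
Reagents that add atoms: triethylsilyl trifluoromethanesulfonate, CC[Si](CC)(CC)OS(=O)(=O)C(F)(F)F
Why: Silylation of a tertiary alcohol with a silyl triflate and a hindered pyridine base; the α-oxygen is capped so that it neither consumes the Grignard reagent nor ties up titanium in step 4.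

Step 4
Reactants: 5 (3R)-3-methyl-3-[(triethylsilyl)oxy]oxolan-2-one; 6 ethylmagnesium bromide (EtMgBr)
Product: 7 1-[(2R)-4-hydroxy-2-[(triethylsilyl)oxy]butan-2-yl]cyclopropan-1-ol
Conditions: Ti(OiPr)4 (30 mol%), 6 (3 equiv, slow addition), THF, 0 °C to rt; sat. aq NH4Cl
Reagents that add atoms: none
Why: Kulinkovich cyclopropanation: the titanacyclopropane formed from 6 and Ti(OiPr)4 inserts the lactone carbonyl and closes onto it, so that C1 becomes a cyclopropanol carbon whose two CH2 groups (future C2 and C3) come from one ethyl group of 6. Lactones are good substrates and the α-silyloxy group activates the carbonyl, although the α-quaternary centre will slow the reaction.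

Step 5
Reactants: 7 1-[(2R)-4-hydroxy-2-[(triethylsilyl)oxy]butan-2-yl]cyclopropan-1-ol
Product: 8 (3R)-1,3-bis[(triethylsilyl)oxy]-3-{1-[(triethylsilyl)oxy]cyclopropyl}butane
Conditions: Et3SiOTf (2.4 equiv), 2,6-lutidine, CH2Cl2, −78 to 0 °C
Reagents that add atoms: triethylsilyl trifluoromethanesulfonate, CC[Si](CC)(CC)OS(=O)(=O)C(F)(F)F
Why: Exhaustive silylation under buffered conditions, the usual way to protect tertiary cyclopropanols without acid-induced ring opening.

Step 6
Reactants: 8 (3R)-1,3-bis[(triethylsilyl)oxy]-3-{1-[(triethylsilyl)oxy]cyclopropyl}butane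
Product: 9 (3R)-3-[(triethylsilyl)oxy]-3-{1-[(triethylsilyl)oxy]cyclopropyl}butanal
Conditions: (COCl)2, DMSO, CH2Cl2, −78 to −30 °C; Et3N, −78 to 0 °C
Reagents that add atoms: none
Why: Swern oxidation applied directly to a primary triethylsilyl ether, a known chemoselective variant: the chlorosulfonium reagent cleaves the unhindered primary Si–O bond and oxidises that carbon in the same pot, while the two tertiary silyl ethers are too hindered to react.

Step 7
Reactants: 10 but-2-yn-1-ol
Product: 12 (2Z)-3-iodobut-2-en-1-ol, via cyclic alkenylalanate 11 (not isolated)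
Conditions: NaAlH2(OCH2CH2OCH3)2, THF, 0 °C to rt; EtOAc; then I2, THF, −78 °C
Reagents that add atoms: iodine, II
Why: Hydroxyl-directed trans-hydroalumination: the aluminium alkoxide delivers hydride to the proximal alkyne carbon (future C5) and aluminium to the distal one (future C4) within a five-membered chelate, and iodinolysis with retention gives the Z iodide with iodine cis to the CH2OH carbon.

Step 8
Reactants: 12 (2Z)-3-iodobut-2-en-1-ol
Product: 13 (2Z)-3-iodobut-2-enal
Conditions: MnO2 (activated), CH2Cl2, rt, dark; filtered and used directly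
Reagents that add atoms: none
Why: Allylic oxidation with MnO2 is neutral and mild enough to preserve the Z geometry; the enal is not stored, to avoid isomerisation.

Step 9
Reactants: 13 (2Z)-3-iodobut-2-enal; 14 vinylmagnesium bromide (CH2=CHMgBr)
Product: 15 rac-(4Z)-5-iodohexa-1,4-dien-3-ol
Conditions: THF, −78 °C; sat. aq NH4Cl
Reagents that add atoms: none
Why: Grignard 1,2-addition to the enal at low temperature, where the alkenyl iodide does not undergo exchange; the vinyl carbon bonded to the carbinol becomes C7.

Step 10
Reactants: 15 rac-(4Z)-5-iodohexa-1,4-dien-3-ol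
Product: 16 (3S,4Z)-5-iodohexa-1,4-dien-3-ol
Conditions: Novozym 435 (immobilised Candida antarctica lipase B), vinyl acetate, MTBE, 30 °C, stopped near 55% conversion; chromatography
Reagents that add atoms: none
Why: Lipase-catalysed kinetic resolution by acyl transfer: by the empirical size rule for this enzyme (vinyl as the medium group, the iodoalkenyl group as the large one) the R enantiomer should be acetylated and the S alcohol (future C6) left behind.

Step 11
Reactants: 16 (3S,4Z)-5-iodohexa-1,4-dien-3-ol; 17 2-(bromomethyl)prop-2-enoic acid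
Product: 18 (3S,4Z)-5-iodohexa-1,4-dien-3-yl 2-(bromomethyl)prop-2-enoate
Conditions: N,N'-diisopropylcarbodiimide, DMAP (10 mol%), CH2Cl2, 0 °C
Reagents that add atoms: none
Why: Steglich esterification under neutral conditions, which the acid-sensitive bis-allylic alcohol tolerates; catalytic DMAP at 0 °C limits attack on the allylic bromide. 17 supplies C11, C12 and C13.

Step 12
Reactants: 18 (3S,4Z)-5-iodohexa-1,4-dien-3-yl 2-(bromomethyl)prop-2-enoate
Product: 19 (5S)-3-(bromomethyl)-5-[(1Z)-2-iodoprop-1-en-1-yl]furan-2(5H)-one
Conditions: second-generation Hoveyda–Grubbs catalyst (5–10 mol%), toluene (5 mM), 80 °C, argon sparge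
Reagents that add atoms: none
Why: Ring-closing metathesis of an allylic 2-substituted acrylate to an α-substituted butenolide, a much-used ring construction; the catalyst loads at the monosubstituted vinyl group and closes onto the acrylate, while the trisubstituted, electron-poor iodoalkene stays out.

Step 13
Reactants: 19 (5S)-3-(bromomethyl)-5-[(1Z)-2-iodoprop-1-en-1-yl]furan-2(5H)-one
Product: 20 (5S)-5-[(1Z)-2-iodoprop-1-en-1-yl]-3-[(tributylstannyl)methyl]furan-2(5H)-one
Conditions: Zn dust, Bu3SnCl, THF/sat. aq NH4Cl, 0 °C to rt
Reagents that add atoms: tributyltin chloride, CCCC[Sn](Cl)(CCCC)CCCC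
Why: Zinc-mediated Barbier-type stannylation of an allylic bromide in aqueous THF: zinc inserts into the activated allylic C–Br bond and not into the alkenyl C–I bond, and Bu3SnCl traps the allylzinc to give the conjugated primary allylstannane, the thermodynamically preferred regioisomer.

Step 14
Reactants: 20 (5S)-5-[(1Z)-2-iodoprop-1-en-1-yl]-3-[(tributylstannyl)methyl]furan-2(5H)-one; 9 (3R)-3-[(triethylsilyl)oxy]-3-{1-[(triethylsilyl)oxy]cyclopropyl}butanal
Product: 21 (4R,5S)-4-[(1R,3R)-1-hydroxy-3-[(triethylsilyl)oxy]-3-{1-[(triethylsilyl)oxy]cyclopropyl}butyl]-5-[(1Z)-2-iodoprop-1-en-1-yl]-3-methylideneoxolan-2-one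
Conditions: BF3·OEt2 (2 equiv), CH2Cl2, −78 °C; sat. aq NaHCO3; aq KF
Reagents that add atoms: none
Why: Lewis-acid-promoted allylstannane addition (SE2' through C7, open transition state), which also moves the ring alkene to the exocyclic C11=C13 position. C7 is set by attack on the butenolide face opposite the C6 substituent (trans lactone). C8 is set by the antiperiplanar open transition state, which turns the aldehyde chain away from C6 and gives the 7,8-syn isomer (8R), the sense also favoured by polar 1,3-anti induction from the C10 silyloxy group.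

Step 15
Reactants: 21 (4R,5S)-4-[(1R,3R)-1-hydroxy-3-[(triethylsilyl)oxy]-3-{1-[(triethylsilyl)oxy]cyclopropyl}butyl]-5-[(1Z)-2-iodoprop-1-en-1-yl]-3-methylideneoxolan-2-one; 22 isovaleryl chloride (3-methylbutanoyl chloride)
Product: 23 (1R,3R)-1-[(2S,3R)-2-[(1Z)-2-iodoprop-1-en-1-yl]-4-methylidene-5-oxooxolan-3-yl]-3-[(triethylsilyl)oxy]-3-{1-[(triethylsilyl)oxy]cyclopropyl}butyl 3-methylbutanoate
Conditions: pyridine, DMAP (cat.), CH2Cl2, 0 °C to rt
Reagents that add atoms: none
Why: Acylation of the hindered secondary alcohol with an acid chloride under nucleophilic catalysis; esterifying C8 also removes the only hydroxyl that could translactonise.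

Step 16
Reactants: 23 (1R,3R)-1-[(2S,3R)-2-[(1Z)-2-iodoprop-1-en-1-yl]-4-methylidene-5-oxooxolan-3-yl]-3-[(triethylsilyl)oxy]-3-{1-[(triethylsilyl)oxy]cyclopropyl}butyl 3-methylbutanoate
Product: 24 (1R,3R)-1-[(2S,3R,4R)-4-[(dimethylamino)methyl]-2-[(1Z)-2-iodoprop-1-en-1-yl]-5-oxooxolan-3-yl]-3-[(triethylsilyl)oxy]-3-{1-[(triethylsilyl)oxy]cyclopropyl}butyl 3-methylbutanoate
Conditions: Me2NH (2 M in THF, 3 equiv), THF, 0 °C to rt
Reagents that add atoms: dimethylamine, CNC
Why: Aza-Michael addition to the α-methylene lactone, much faster than aminolysis of the ester or lactone at this temperature; reversible protonation should give the more stable C11 epimer with the aminomethyl group trans to the C7 substituent.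

Step 17
Reactants: 24 (1R,3R)-1-[(2S,3R,4R)-4-[(dimethylamino)methyl]-2-[(1Z)-2-iodoprop-1-en-1-yl]-5-oxooxolan-3-yl]-3-[(triethylsilyl)oxy]-3-{1-[(triethylsilyl)oxy]cyclopropyl}butyl 3-methylbutanoate
Product: 25 (1R,3R)-1-[(2S,3R,4R)-4-[(dimethylamino)methyl]-2-[(1Z)-2-iodoprop-1-en-1-yl]-5-oxooxolan-3-yl]-3-hydroxy-3-(1-hydroxycyclopropyl)butyl 3-methylbutanoate
Conditions: HF·pyridine, pyridine, THF, 0 °C to rt; sat. aq NaHCO3
Reagents that add atoms: none
Why: Fluoride cleavage of the two tertiary triethylsilyl ethers under buffered, non-basic conditions that leave the esters, the alkenyl iodide and the strained ring intact.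

Step 18
Reactants: 25 (1R,3R)-1-[(2S,3R,4R)-4-[(dimethylamino)methyl]-2-[(1Z)-2-iodoprop-1-en-1-yl]-5-oxooxolan-3-yl]-3-hydroxy-3-(1-hydroxycyclopropyl)butyl 3-methylbutanoate
Product: 26 (3R,3aR,4R,6R,10Z,11aR)-3-[(dimethylamino)methyl]-6-hydroxy-6,10-dimethyl-2,7-dioxo-2,3,3a,4,5,6,7,8,9,11a-decahydrocyclodeca[b]furan-4-yl 3-methylbutanoate
Conditions: Pd(OAc)2 (15 mol%), XPhos (30 mol%), Cs2CO3 (2 equiv), toluene, 70 °C, syringe-pump addition of 25 to a final 2 mM
Reagents that add atoms: none
Why: Proposed new method: zerovalent palladium (formed in situ from Pd(OAc)2 and XPhos) should insert into the C4–I bond with retention of the Z geometry, Cs2CO3 should convert the cyclopropanol into a palladium-bound alkoxide, and strain-driven β-carbon elimination of either of the two equivalent ring bonds should give the C3 alkylpalladium (a palladium homoenolate) and the C1 ketone. C(sp3)–C(sp2) reductive elimination from the resulting eleven-membered palladacycle then forms C3–C4. The closest known reaction type is the intermolecular palladium-catalysed ring-opening cross-coupling of cyclopropanols with aryl and alkenyl halides through palladium homoenolates; closing a ten-membered carbocycle this way is the untested extension. The ring is closed by reductive elimination, a contraction of the palladacycle and not a nucleophilic cyclisation, with the cis C4=C5 alkene ending up endocyclic. No stereocentre is formed; C6, C7, C8 and C10 are spectators and C11, though epimerisable, is erased later. The step needs reductive elimination to outrun β-hydride elimination from C2, which the bulky biaryl phosphine is chosen to secure. It needs ring closure to outrun oligomerisation, which slow addition at high dilution should help, as should the turn imposed by the Z alkene and the two chain ends sitting on the adjacent lactone carbons C6 and C7. It needs the alkenylpalladium to find no alkene to insert, which the amine mask at C13 guarantees.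

Step 19
Reactants: 26 (3R,3aR,4R,6R,10Z,11aR)-3-[(dimethylamino)methyl]-6-hydroxy-6,10-dimethyl-2,7-dioxo-2,3,3a,4,5,6,7,8,9,11a-decahydrocyclodeca[b]furan-4-yl 3-methylbutanoate
Product: 27 {[(3R,3aR,4R,6R,10Z,11aR)-6-hydroxy-6,10-dimethyl-4-[(3-methylbutanoyl)oxy]-2,7-dioxo-2,3,3a,4,5,6,7,8,9,11a-decahydrocyclodeca[b]furan-3-yl]methyl}trimethylazanium iodide
Conditions: MeI (10 equiv), THF, rt, dark
Reagents that add atoms: iodomethane, CI
Why: Menshutkin quaternisation of the tertiary amine; under neutral conditions no other site in 26 is nucleophilic enough to compete.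

Step 20
Reactants: 27 {[(3R,3aR,4R,6R,10Z,11aR)-6-hydroxy-6,10-dimethyl-4-[(3-methylbutanoyl)oxy]-2,7-dioxo-2,3,3a,4,5,6,7,8,9,11a-decahydrocyclodeca[b]furan-3-yl]methyl}trimethylazanium iodide
Product: 28 (3aR,4R,6R,10Z,11aR)-6-hydroxy-6,10-dimethyl-3-methylidene-2,7-dioxo-2,3,3a,4,5,6,7,8,9,11a-decahydrocyclodeca[b]furan-4-yl 3-methylbutanoate
Conditions: sat. aq NaHCO3, CH2Cl2, rt
Reagents that add atoms: none
Why: Hofmann-type E1cB elimination of trimethylamine from the β-ammonio lactone under mild bicarbonate, the standard release of an α-methylene lactone from its amine adduct; C11 becomes sp2 again and the α-ketol and allylic lactone are not exposed to strong base.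

## Compound list

1 | (R)-citramalic acid, (2R)-2-hydroxy-2-methylbutanedioic acid | OC(=O)[C@](C)(O)CC(=O)O | starting material
2 | 2-[(4R)-2,2,4-trimethyl-5-oxo-1,3-dioxolan-4-yl]acetic acid | O=C1OC(C)(C)O[C@]1(C)CC(=O)O | intermediate
3 | (5R)-5-(2-hydroxyethyl)-2,2,5-trimethyl-1,3-dioxolan-4-one | O=C1OC(C)(C)O[C@]1(C)CCO | intermediate
4 | (3R)-3-hydroxy-3-methyloxolan-2-one | O=C1OCC[C@@]1(C)O | intermediate
5 | (3R)-3-methyl-3-[(triethylsilyl)oxy]oxolan-2-one | O=C1OCC[C@@]1(C)O[Si](CC)(CC)CC | intermediate
6 | ethylmagnesium bromide | CC[Mg]Br | starting material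
7 | 1-[(2R)-4-hydroxy-2-[(triethylsilyl)oxy]butan-2-yl]cyclopropan-1-ol | OCC[C@@](C)(O[Si](CC)(CC)CC)C1(O)CC1 | intermediate
8 | (3R)-1,3-bis[(triethylsilyl)oxy]-3-{1-[(triethylsilyl)oxy]cyclopropyl}butane | CC[Si](CC)(CC)OCC[C@@](C)(O[Si](CC)(CC)CC)C1(O[Si](CC)(CC)CC)CC1 | intermediate
9 | (3R)-3-[(triethylsilyl)oxy]-3-{1-[(triethylsilyl)oxy]cyclopropyl}butanal | O=CC[C@@](C)(O[Si](CC)(CC)CC)C1(O[Si](CC)(CC)CC)CC1 | intermediate
10 | but-2-yn-1-ol | CC#CCO | starting material
11 | sodium 2,2-bis(2-methoxyethoxy)-3-methyl-2,5-dihydro-1,2-oxaaluminol-2-uide (cyclic alkenylalanate) | CC1=CCO[Al-]1(OCCOC)OCCOC.[Na+] | intermediate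
12 | (2Z)-3-iodobut-2-en-1-ol | C/C(I)=C/CO | intermediate
13 | (2Z)-3-iodobut-2-enal | C/C(I)=C/C=O | intermediate
14 | vinylmagnesium bromide | C=C[Mg]Br | starting material
15 | rac-(4Z)-5-iodohexa-1,4-dien-3-ol | C=CC(O)/C=C(/C)I | intermediate
16 | (3S,4Z)-5-iodohexa-1,4-dien-3-ol | C=C[C@H](O)/C=C(/C)I | intermediate
17 | 2-(bromomethyl)prop-2-enoic acid | C=C(CBr)C(=O)O | starting material
18 | (3S,4Z)-5-iodohexa-1,4-dien-3-yl 2-(bromomethyl)prop-2-enoate | C=C[C@H](OC(=O)C(=C)CBr)/C=C(/C)I | intermediate
19 | (5S)-3-(bromomethyl)-5-[(1Z)-2-iodoprop-1-en-1-yl]furan-2(5H)-one | BrCC1=C[C@@H](/C=C(/C)I)OC1=O | intermediate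
20 | (5S)-5-[(1Z)-2-iodoprop-1-en-1-yl]-3-[(tributylstannyl)methyl]furan-2(5H)-one | CCCC[Sn](CCCC)(CCCC)CC1=C[C@@H](/C=C(/C)I)OC1=O | intermediate
21 | (4R,5S)-4-[(1R,3R)-1-hydroxy-3-[(triethylsilyl)oxy]-3-{1-[(triethylsilyl)oxy]cyclopropyl}butyl]-5-[(1Z)-2-iodoprop-1-en-1-yl]-3-methylideneoxolan-2-one | CC[Si](CC)(CC)OC1(CC1)[C@](C)(O[Si](CC)(CC)CC)C[C@@H](O)[C@@H]2[C@@H](/C=C(/C)I)OC(=O)C2=C | intermediate
22 | isovaleryl chloride (3-methylbutanoyl chloride) | CC(C)CC(Cl)=O | starting material
23 | (1R,3R)-1-[(2S,3R)-2-[(1Z)-2-iodoprop-1-en-1-yl]-4-methylidene-5-oxooxolan-3-yl]-3-[(triethylsilyl)oxy]-3-{1-[(triethylsilyl)oxy]cyclopropyl}butyl 3-methylbutanoate | CC[Si](CC)(CC)OC1(CC1)[C@](C)(O[Si](CC)(CC)CC)C[C@@H](OC(=O)CC(C)C)[C@@H]2[C@@H](/C=C(/C)I)OC(=O)C2=C | intermediate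
24 | (1R,3R)-1-[(2S,3R,4R)-4-[(dimethylamino)methyl]-2-[(1Z)-2-iodoprop-1-en-1-yl]-5-oxooxolan-3-yl]-3-[(triethylsilyl)oxy]-3-{1-[(triethylsilyl)oxy]cyclopropyl}butyl 3-methylbutanoate | CC[Si](CC)(CC)OC1(CC1)[C@](C)(O[Si](CC)(CC)CC)C[C@@H](OC(=O)CC(C)C)[C@@H]2[C@@H](/C=C(/C)I)OC(=O)[C@H]2CN(C)C | intermediate
25 | (1R,3R)-1-[(2S,3R,4R)-4-[(dimethylamino)methyl]-2-[(1Z)-2-iodoprop-1-en-1-yl]-5-oxooxolan-3-yl]-3-hydroxy-3-(1-hydroxycyclopropyl)butyl 3-methylbutanoate | OC1(CC1)[C@](C)(O)C[C@@H](OC(=O)CC(C)C)[C@@H]2[C@@H](/C=C(/C)I)OC(=O)[C@H]2CN(C)C | intermediate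
26 | (3R,3aR,4R,6R,10Z,11aR)-3-[(dimethylamino)methyl]-6-hydroxy-6,10-dimethyl-2,7-dioxo-2,3,3a,4,5,6,7,8,9,11a-decahydrocyclodeca[b]furan-4-yl 3-methylbutanoate | CN(C)C[C@@H]1C(=O)O[C@@H]2/C=C(/C)CCC(=O)[C@](C)(O)C[C@@H](OC(=O)CC(C)C)[C@@H]12 | intermediate
27 | {[(3R,3aR,4R,6R,10Z,11aR)-6-hydroxy-6,10-dimethyl-4-[(3-methylbutanoyl)oxy]-2,7-dioxo-2,3,3a,4,5,6,7,8,9,11a-decahydrocyclodeca[b]furan-3-yl]methyl}trimethylazanium iodide | C[N+](C)(C)C[C@@H]1C(=O)O[C@@H]2/C=C(/C)CCC(=O)[C@](C)(O)C[C@@H](OC(=O)CC(C)C)[C@@H]12.[I-] | intermediate
28 | (3aR,4R,6R,10Z,11aR)-6-hydroxy-6,10-dimethyl-3-methylidene-2,7-dioxo-2,3,3a,4,5,6,7,8,9,11a-decahydrocyclodeca[b]furan-4-yl 3-methylbutanoate (CNP0105188.1) | C=C1C(=O)O[C@@H]2/C=C(/C)CCC(=O)[C@](C)(O)C[C@@H](OC(=O)CC(C)C)[C@@H]12 | target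

## Step count and least certain steps

Total: 20 steps. Longest linear sequence: 14 steps (10 to 28, steps 7–13 and 14–20). The other branch (1 to 28) runs through 13 steps (1–6 and 14–20).

**Step 18 (key step, proposed new method).** Most likely failure: the eleven-membered palladacycle forms or reductively eliminates too slowly. Intermolecular coupling (oligomers), β-hydride elimination from C2 followed by reduction of the alkenyl iodide, or base-induced loss of the amine mask with Heck-type consumption of the methylene would then take over. Fallback (known reaction types only; sets out from 7 and 16, rejoins at 28): the same C3–C4 bond is made first, intermolecularly, and the ring is closed at C7–C8.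
- Selective silylation of the primary hydroxyl of 7 (Et3SiCl, imidazole) would give the mono-protected cyclopropanol F1.
- Its intermolecular palladium-catalysed ring-opening coupling with 16, the precedented form of the reaction, would give the keto dienol F2.
- Esterification with 17 as in step 11 would give the 2-(bromomethyl)acrylate F3.
- Ring-closing metathesis as in step 12 would give the bromomethyl butenolide F4.
- Zinc-mediated stannylation as in step 13 would give the stannylmethyl butenolide F5.
- Swern oxidation of the primary silyl ether as in step 6 would give the aldehyde F6.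
- BF3·OEt2 at high dilution would close the ring by intramolecular allylstannane–aldehyde addition, a known closure for medium and large carbocycles bearing an α-methylene lactone, to the hydroxy germacranolide F7.
- Acylation with 22 would give the silyl-protected ester F8, and HF·pyridine would release 28.

No amine mask is needed on this path, but C7 and C8 would be set inside a macrocyclic transition state.

**Step 14.** Most likely failure: erosion of simple diastereoselection at C8 (a synclinal instead of antiperiplanar arrangement), Lewis-acid opening of the silyloxycyclopropane, or translactonisation of the product alkoxide. Fallback (sets out from 19 and 9, rejoins at 23): an indium-mediated Barbier coupling in aqueous THF, neutral and proceeding through a closed chair transition state, should give the C8 epimer F9 with the same trans lactone. A Mitsunobu esterification with isovaleric acid (PPh3, diisopropyl azodicarboxylate) would invert C8 and install the ester, giving 23. The displacement is at a hindered carbinol, so this is a reserve and not the first choice.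

**Step 13.** Most likely failure: allylic transposition during tin transfer (tin at C7 in place of C13), or protonation of the allylzinc before it is trapped. Fallback (sets out from 18, rejoins at 20): the stannylation is moved ahead of the ring closure, where the two allyl termini are equivalent CH2 groups and no regiochemical question arises. Zn and Bu3SnCl on 18 would give the acyclic stannyl ester F10, and ring-closing metathesis of F10 would give 20.

**Step 12.** Most likely failure: slow closure onto the electron-poor 1,1-disubstituted alkene, with dimerisation at the vinyl group or catalyst loss through the allylic bromide. Fallback (sets out from 16, rejoins at 19): acylation of 16 with acryloyl chloride would give the acrylate F11, whose ring-closing metathesis to the unsubstituted butenolide F12 is undemanding. A Morita–Baylis–Hillman reaction of F12 with aqueous formaldehyde (imidazole) would give the hydroxymethyl butenolide F13, and CBr4/PPh3 would convert it to 19. The price is a base-mediated step on a butenolide whose C6 hydrogen is acidic.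

**Step 4.** Most likely failure: sluggish carbonyl insertion at the α-quaternary lactone, leading to incomplete conversion or simple ethyl addition. Fallback (sets out from 5, rejoins at 8): MeLi at −78 °C would open 5 to the methyl ketone F14 (in equilibrium with its lactol). Et3SiCl/imidazole would give the primary silyl ether F15. LDA and Et3SiCl would give the silyl enol ether F16; enolisation has only one direction because the other α-carbon is quaternary. A Simmons–Smith cyclopropanation (ZnEt2, CH2I2) of F16 would give 8 directly.

Further compounds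
F1 | step 18 | 1-{(2R)-2,4-bis[(triethylsilyl)oxy]butan-2-yl}cyclopropan-1-ol | CC[Si](CC)(CC)OCC[C@@](C)(O[Si](CC)(CC)CC)C1(O)CC1
F2 | step 18 | (3R,7Z,9S)-9-hydroxy-3,7-dimethyl-1,3-bis[(triethylsilyl)oxy]undeca-7,10-dien-4-one | CC[Si](CC)(CC)OCC[C@@](C)(O[Si](CC)(CC)CC)C(=O)CC/C(C)=C\[C@@H](O)C=C
F3 | step 18 | (3S,4Z,9R)-5,9-dimethyl-8-oxo-9,11-bis[(triethylsilyl)oxy]undeca-1,4-dien-3-yl 2-(bromomethyl)prop-2-enoate | CC[Si](CC)(CC)OCC[C@@](C)(O[Si](CC)(CC)CC)C(=O)CC/C(C)=C\[C@@H](OC(=O)C(=C)CBr)C=C
F4 | step 18 | (5R)-3-(bromomethyl)-5-{(1Z,6R)-2,6-dimethyl-5-oxo-6,8-bis[(triethylsilyl)oxy]oct-1-en-1-yl}furan-2(5H)-one | CC[Si](CC)(CC)OCC[C@@](C)(O[Si](CC)(CC)CC)C(=O)CC/C(C)=C\[C@H]1OC(=O)C(CBr)=C1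
F5 | step 18 | (5R)-5-{(1Z,6R)-2,6-dimethyl-5-oxo-6,8-bis[(triethylsilyl)oxy]oct-1-en-1-yl}-3-[(tributylstannyl)methyl]furan-2(5H)-one | CC[Si](CC)(CC)OCC[C@@](C)(O[Si](CC)(CC)CC)C(=O)CC/C(C)=C\[C@H]1OC(=O)C(C[Sn](CCCC)(CCCC)CCCC)=C1
F6 | step 18 | (3R,7Z)-3,7-dimethyl-4-oxo-8-{(2R)-5-oxo-4-[(tributylstannyl)methyl]-2,5-dihydrofuran-2-yl}-3-[(triethylsilyl)oxy]oct-7-enal | O=CC[C@@](C)(O[Si](CC)(CC)CC)C(=O)CC/C(C)=C\[C@H]1OC(=O)C(C[Sn](CCCC)(CCCC)CCCC)=C1
F7 | step 18 | (3aR,4R,6R,10Z,11aR)-4-hydroxy-6,10-dimethyl-3-methylidene-6-[(triethylsilyl)oxy]-3a,4,5,6,8,9-hexahydrocyclodeca[b]furan-2,7(3H,11aH)-dione | C=C1C(=O)O[C@@H]2/C=C(/C)CCC(=O)[C@](C)(O[Si](CC)(CC)CC)C[C@@H](O)[C@@H]12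
F8 | step 18 | (3aR,4R,6R,10Z,11aR)-6,10-dimethyl-3-methylidene-2,7-dioxo-6-[(triethylsilyl)oxy]-2,3,3a,4,5,6,7,8,9,11a-decahydrocyclodeca[b]furan-4-yl 3-methylbutanoate | C=C1C(=O)O[C@@H]2/C=C(/C)CCC(=O)[C@](C)(O[Si](CC)(CC)CC)C[C@@H](OC(=O)CC(C)C)[C@@H]12
F9 | step 14 | (4R,5S)-4-[(1S,3R)-1-hydroxy-3-[(triethylsilyl)oxy]-3-{1-[(triethylsilyl)oxy]cyclopropyl}butyl]-5-[(1Z)-2-iodoprop-1-en-1-yl]-3-methylideneoxolan-2-one | CC[Si](CC)(CC)OC1(CC1)[C@](C)(O[Si](CC)(CC)CC)C[C@H](O)[C@@H]2[C@@H](/C=C(/C)I)OC(=O)C2=C
F10 | step 13 | (3S,4Z)-5-iodohexa-1,4-dien-3-yl 2-[(tributylstannyl)methyl]prop-2-enoate | C=C[C@H](OC(=O)C(=C)C[Sn](CCCC)(CCCC)CCCC)/C=C(/C)I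
F11 | step 12 | (3S,4Z)-5-iodohexa-1,4-dien-3-yl prop-2-enoate | C=C[C@H](OC(=O)C=C)/C=C(/C)I
F12 | step 12 | (5S)-5-[(1Z)-2-iodoprop-1-en-1-yl]furan-2(5H)-one | O=C1C=C[C@@H](/C=C(/C)I)O1
F13 | step 12 | (5S)-3-(hydroxymethyl)-5-[(1Z)-2-iodoprop-1-en-1-yl]furan-2(5H)-one | OCC1=C[C@@H](/C=C(/C)I)OC1=O
F14 | step 4 | (3R)-5-hydroxy-3-methyl-3-[(triethylsilyl)oxy]pentan-2-one | OCC[C@@](C)(O[Si](CC)(CC)CC)C(C)=O
F15 | step 4 | (3R)-3-methyl-3,5-bis[(triethylsilyl)oxy]pentan-2-one | CC[Si](CC)(CC)OCC[C@@](C)(O[Si](CC)(CC)CC)C(C)=O
F16 | step 4 | (3R)-3-methyl-2,3,5-tris[(triethylsilyl)oxy]pent-1-ene | CC[Si](CC)(CC)OCC[C@@](C)(O[Si](CC)(CC)CC)C(=C)O[Si](CC)(CC)CC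
A1 | alternative 1 | (3aS,4R,6R,10Z,11aR)-4-[(tert-butyldimethylsilyl)oxy]-6-hydroxy-6,10-dimethyl-3-methylidene-3a,4,5,6,8,9-hexahydrocyclodeca[b]furan-2,7(3H,11aH)-dione | C=C1C(=O)O[C@@H]2/C=C(/C)CCC(=O)[C@](C)(O)C[C@@H](O[Si](C)(C)C(C)(C)C)[C@@H]12
A2 | alternative 2 | (2Z,6E,9R)-9-[(4-methoxyphenyl)methoxy]-3,7-dimethylcyclodeca-2,6-dien-1-one | C1/C(C)=C\C(=O)C[C@H](OCc2ccc(OC)cc2)C/C(C)=C/C1
A3 | alternative 3 | 8-oxo-10-hydroxy germacranolide with C1 as a 1,3-dithiane carbon (germacranolide numbering: 4Z,6R,7S,10R; 11(13)-methylene) | C=C1C(=O)O[C@@H]2/C=C(/C)CCC3(SCCCS3)[C@](C)(O)CC(=O)[C@@H]12
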